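Compound numbers used throughout: 1–9 are the ring A series, 10–16 the ring B series, 17 is carbon dioxide, 18 and 19 are the reactive intermediates of the coupling, 20 is its product and 21 is the target.

## The problem

The target 21 is a diaryl ether of two heavily substituted benzene rings. Ring A carries OMe at C1, H at C2, CO2H at C3, the ether oxygen at C4, OH at C5 and Cl at C6. Ring B carries CO2H at C1', OH at C2', CH3 at C4' and the ether oxygen at C6'. The ether oxygen therefore sits between two ortho substituents on the ring A side (C3 carboxyl, C5 hydroxyl) and next to a carboxyl on the ring B side, which makes classical copper- or SNAr-based ether formation unattractive. There are no stereocentres and the ether rotates freely, so the whole difficulty is regiochemical: five different substituents on ring A and a 1,2,3-trisubstituted O/CO2H/O array on ring B. Several groups limit the choice of reagents. The aryl chloride rules out hydrogenolysis and careless halogen–metal exchange. The single methyl ether rules out global Lewis-acid dealkylation. The ring B acid is a 2,6-dioxygenated benzoic acid that can lose CO2 in hot acid. The C1' carboxyl and the C5 hydroxyl flank the ether and could lactonise to a seven-membered depsidone if the acid is activated. The enabling feature is on ring B: the ether oxygen at C6' and the carboxyl at C1' are on adjacent carbons, with the C2' oxygen on the other side of C1'. This is exactly the pattern left when a nucleophile and then an electrophile add across a 3-alkoxybenzyne.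

## Retrosynthesis

**21 to 20.** The last disconnection removes only protecting groups: the two O–CH2OCH3 bonds at C5–O and C2'–O. Methoxymethyl ethers are chosen over benzyl ethers (hydrogenolysis would endanger C6–Cl) and over methyl ethers (their cleavage would not spare the C1 methoxy group). Dilute acid at room temperature is all the forward step needs. Both acetals also have a function earlier: the one on ring A leaves the C4 oxygen as the only phenoxide, and the one on ring B directs the aryne addition.

**20 to 9, 16 and 17.** The O–C6' ether bond and the C1'–carboxyl bond are cut together. This leads back to the ring A salicylic acid 9 (used as its dipotassium salt 18), the aryne 19 released from silyl triflate 16, and carbon dioxide 17. The neighbouring cuts are less attractive. Cutting O–C4 would need a hexasubstituted ring A electrophile. Cutting O–C6' alone (copper-mediated coupling with an ortho-carbonyl aryl halide) asks a doubly ortho-substituted, hydrogen-bonded phenol to attack a hindered C–halogen bond. In the chosen cut the same phenoxide meets an unhindered, very electrophilic triple bond, and the carboxyl arrives as the free acid, so no hindered 2,6-disubstituted benzoate ester has to be hydrolysed later. The forward reaction has to deliver regioselective addition across the aryne, phenoxide rather than carboxylate attack, and CO2 capture faster than protonation. Both fragments are simple benzenes of comparable size, so the route is convergent.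

**9 to 8 to 7.** The ring A carboxyl carbon (bond to C3) is traced to the aldehyde 8 and from there to the phenol 7 by ortho-formylation. In 7 only one carbon ortho to the hydroxyl is free and the para carbon carries OMe, so the formyl group can go to one place only. This is preferred to carboxylation of the phenol under forcing conditions, which the acetal would not survive.

**7 to 4 to 2 to 1.** The C5–O bond and the C6–Cl bond are both made by directed ortho-metalation, starting from 3-methoxyphenol 1. The first lithiation of MOM ether 2 occurs between the two oxygens and puts chlorine there (4). The second is steered by the stronger OMOM director to the remaining position next to it and is converted to the phenol 7. The obvious alternative, electrophilic chlorination of a 3,5-dioxygenated benzoate followed by formylation and Dakin oxidation, was rejected. Electrophilic halogenation of such resorcinol esters tends to attack the carbon next to the ester and not the carbon between the oxygens, so the chlorine position would not be secure.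

**16 to 15 to 14 to 12 to 11 to 10.** The triflate is the last bond made. The C–Si bond is installed by metalation of carbamate 12 at the carbon flanked by the carbamate and the OMOM group, and the carbamate in 14 is then reduced off to give silylphenol 15. Carbamate 12 comes from orcinol 10 through the mono-MOM ether 11. The only unselective operation is the statistical mono-protection of a cheap symmetrical diol.

## Roads not taken

**Alternative 1:** Ring A is built last, around a preformed ether, by a photochemical Wolff rearrangement and benzannulation. The diazo ketone A2, which already carries ring B as an enol ether, would give a vinylketene on irradiation. This adds the silyl ynol ether A3 in a [2+2] sense, and on heating the cyclobutenone opens and the dienylketene closes to the phenol A1. The cut is at C5–C6, C1–C2 and C4–C5 of ring A.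
- Merits: the hindered ether is never made by substitution at an aromatic carbon, every ring A substituent is placed by the connectivity of the components, and the silyl group at C6 guarantees the chlorine position by ipso-chlorodesilylation. In regiochemical certainty for ring A this road is at least as good as the chosen one.
- Weak points: A2 is a diazo ketone conjugated to a doubly activated aryloxy-acrylate and is likely to be fragile. A3 is not a catalogue reagent. Ring B must still be made in full as a differentiated orsellinate. After the annulation there remain chlorodesilylation, acetal removal and two ester hydrolyses, one of them at the di-ortho-substituted ring B ester, which is notoriously slow.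
- Comparison: the chosen plan answers the regiochemical advantage with two directed metalations that are equally unambiguous. It is shorter, convergent, and delivers both carboxyls as free acids.

**Alternative 2:** Ring B is made by an anionic cascade on the same ring A acid 9. Its phenoxide would add to the ynoate β-carbon of the enynedioate A5, and the resulting carbanion at C1' would attack the methyl ester to close ring B (O–C6' and C1'–C2' formed). Tautomerisation would give the phenol A4.
- Merits: there is no aryne, no gas and no fluoride. The ether oxygen position is fixed by polarity, so the regiochemical question of the chosen plan does not arise. The C2' hydroxyl emerges unprotected, and the tert-butyl ester would fall off in the same acid step as the acetal. In these respects it is cleaner on paper than the chosen route.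
- Weak points: A5 has an acidic methylene between an alkene and an ester and a conjugated enyne that invites isomerisation and 1,6-addition. The cyclisation needs the transient vinyl anion to acylate before it is protonated, and after protonation the β-aryloxy enoate is no longer nucleophilic at C1'. The cascade is as unprecedented as the three-component coupling.
- Comparison: both key steps are new, but the chosen one uses two stable, storable partners, and its most likely failure (protonation) leaves a clean by-product and not a polymerised chain.

**Alternative 3:** Ring B is closed by olefin metathesis. The triene A7 (acryloyl and methallyl groups on an aryloxy-alkylidene β-keto ester) would be treated with RuCl2(H2IMes)(PCy3)(=CHPh). Loss of ethylene forms C3'=C4', and the cyclohexadienone enolises to the phenol A6.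
- Merits: metathesis followed by aromatisation is established chemistry and runs under neutral conditions. In precedent for the key step this road is better than the chosen plan.
- Weak points: A7 must be assembled linearly on the hindered ring A phenol as a tetrasubstituted, doubly acylated enol ether bearing a polymerisable acryloyl group. The metathesis must join an electron-poor alkene to a 1,1-disubstituted one. The product still carries a hindered ring B methyl ester whose hydrolysis beside a free ortho phenol is difficult.
- Comparison: the chosen plan accepts a less certain key step in exchange for about half the number of operations and full convergence, and it carries a fallback built on known chemistry.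

Key step: step 11

Assumption: the target is achiral and is taken as drawn; 3-bromo-5-methylphenol, needed only in one fallback, is taken to be a catalogue compound.

## Route

Step 1
Reactants: 1 3-methoxyphenol
Product: 2 1-methoxy-3-(methoxymethoxy)benzene
Conditions: NaH, MOMCl, THF, 0 °C to rt
Reagents that add atoms: chloromethyl methyl ether, COCCl
Why: O-alkylation of the sodium phenoxide with an α-chloro ether (standard MOM protection); the acetal is later both the catechol protecting group and the strongest metalation director on the ring.

Step 2
Reactants: 2 1-methoxy-3-(methoxymethoxy)benzene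
Product: 4 2-chloro-1-methoxy-3-(methoxymethoxy)benzene, via C2 aryllithium 3 (not isolated)
Conditions: n-BuLi, THF, 0 °C to rt; C2Cl6, −78 °C to rt
Reagents that add atoms: hexachloroethane, ClC(Cl)(Cl)C(Cl)(Cl)Cl
Why: Directed ortho-metalation at the carbon coordinated by both oxygens, the kinetic site of 1,3-dioxygenated benzenes, followed by chlorine transfer from C2Cl6; the halogen is thereby fixed between the two oxygens.

Step 3
Reactants: 4 2-chloro-1-methoxy-3-(methoxymethoxy)benzene
Product: 7 3-chloro-4-methoxy-2-(methoxymethoxy)phenol, via C4 aryllithium 5 (not isolated), via dimethyl arylboronate 6 (not isolated)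
Conditions: s-BuLi, TMEDA, THF, −78 °C; B(OMe)3, −78 °C to rt; H2O2, aq NaOH, 0 °C
Reagents that add atoms: hydrogen peroxide, OO
Why: Second directed ortho-metalation, steered by the better-chelating OMOM group and not by OMe, then borylation and oxidative C–B to C–O conversion; both carbons next to chlorine are substituted, so 5 cannot eliminate to an aryne, and aryl chlorides exchange only slowly with s-BuLi at −78 °C.

Step 4
Reactants: 7 3-chloro-4-methoxy-2-(methoxymethoxy)phenol
Product: 8 4-chloro-2-hydroxy-5-methoxy-3-(methoxymethoxy)benzaldehyde
Conditions: MgCl2, Et3N, (CH2O)n, MeCN, reflux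
Reagents that add atoms: formaldehyde (as paraformaldehyde), C=O
Why: Magnesium-mediated ortho-formylation of a phenol (Casnati–Skattebøl): the magnesium phenoxide delivers formaldehyde to the only free ortho carbon and a second formaldehyde oxidises the benzylic alkoxide to the aldehyde; the para carbon is blocked by OMe and the basic medium spares the acetal.

Step 5
Reactants: 8 4-chloro-2-hydroxy-5-methoxy-3-(methoxymethoxy)benzaldehyde
Product: 9 4-chloro-2-hydroxy-5-methoxy-3-(methoxymethoxy)benzoic acid
Conditions: NaClO2, NaH2PO4, 2-methyl-2-butene, t-BuOH/H2O, rt
Reagents that add atoms: sodium chlorite, [Na+].[O-]Cl=O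
Why: Pinnick oxidation of the aldehyde under phosphate buffer, mild enough for the MOM acetal; the alkene scavenger removes hypochlorous acid before it can chlorinate or oxidise the electron-rich phenol.

Step 6
Reactants: 10 orcinol (5-methylbenzene-1,3-diol)
Product: 11 3-(methoxymethoxy)-5-methylphenol
Conditions: NaH (1 equiv), MOMCl (1 equiv), DMF, 0 °C
Reagents that add atoms: chloromethyl methyl ether, COCCl
Why: Statistical mono-alkylation of a symmetrical resorcinol; the monoether should be separable from recoverable orcinol and from the bis-ether by chromatography.

Step 7
Reactants: 11 3-(methoxymethoxy)-5-methylphenol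
Product: 12 3-(methoxymethoxy)-5-methylphenyl N,N-diethylcarbamate
Conditions: NaH, Et2NCOCl, THF, 0 °C to rt
Reagents that add atoms: N,N-diethylcarbamoyl chloride, CCN(CC)C(=O)Cl
Why: O-carbamoylation of the sodium phenoxide; the diethylcarbamate is among the strongest oxygen-based metalation directors and has no N–H to interfere.

Step 8
Reactants: 12 3-(methoxymethoxy)-5-methylphenyl N,N-diethylcarbamate
Product: 14 3-(methoxymethoxy)-5-methyl-2-(trimethylsilyl)phenyl N,N-diethylcarbamate, via C2 aryllithium 13 (not isolated)
Conditions: s-BuLi, TMEDA, THF, −78 °C; TMSCl, −78 °C to rt
Reagents that add atoms: chlorotrimethylsilane, C[Si](C)(C)Cl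
Why: Directed ortho-metalation at the carbon flanked by the carbamate and the OMOM group (cooperative direction), with silyl quench at −78 °C before the anionic ortho-Fries shift can set in; the methyl group is ortho to neither director, so lateral metalation is not expected.

Step 9
Reactants: 14 3-(methoxymethoxy)-5-methyl-2-(trimethylsilyl)phenyl N,N-diethylcarbamate
Product: 15 3-(methoxymethoxy)-5-methyl-2-(trimethylsilyl)phenol
Conditions: LiAlH4, THF, 0 °C to reflux; aq KNaC4H4O6 work-up
Reagents that add atoms: none
Why: Hydride reduction of the aryl carbamate: attack at the carbonyl expels the aryloxide and the formamide is reduced on to the tertiary amine; the aryl–silicon bond and the acetal are inert to hydride, and the neutral tartrate work-up avoids protodesilylation.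

Step 10
Reactants: 15 3-(methoxymethoxy)-5-methyl-2-(trimethylsilyl)phenol
Product: 16 3-(methoxymethoxy)-5-methyl-2-(trimethylsilyl)phenyl trifluoromethanesulfonate
Conditions: Tf2O, pyridine, CH2Cl2, 0 °C
Reagents that add atoms: trifluoromethanesulfonic anhydride, O=S(=O)(OS(=O)(=O)C(F)(F)F)C(F)(F)F
Why: O-sulfonylation of the phenol buffered by pyridine, the standard final step to ortho-silylaryl triflates; the base keeps the medium from becoming acidic enough to touch the acetal or the arylsilane.

Step 11
Reactants: 9 4-chloro-2-hydroxy-5-methoxy-3-(methoxymethoxy)benzoic acid; 16 3-(methoxymethoxy)-5-methyl-2-(trimethylsilyl)phenyl trifluoromethanesulfonate; 17 carbon dioxide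
Product: 20 2-[2-carboxy-3-(methoxymethoxy)-5-methylphenoxy]-4-chloro-5-methoxy-3-(methoxymethoxy)benzoic acid, via dipotassium phenoxide carboxylate 18 (not isolated), via aryne 19 (not isolated)
Conditions: 9, KH (2 equiv), THF, 0 °C to rt; then 18-crown-6, KF, CO2 (1 atm), 16 added slowly, THF, 0 °C to rt; cold 1 M HCl to pH 3
Reagents that add atoms: none
Why: Proposed new method: fluoride attacks silicon in 16 and the aryl anion expels triflate to give aryne 19; the phenoxide oxygen of 18 adds to the aryne carbon remote from the OMOM group (C6'), and the aryl anion thus formed at C1', stabilised inductively by the adjacent OMOM oxygen, is carboxylated by CO2, so the O–C6' and C1'–carboxyl bonds form in one operation. The closest known reaction types are the fluoride-induced O-arylation of phenols by ortho-silylaryl triflates and the aryne–amine–CO2 three-component coupling that gives anthranilic acids; the phenoxide–aryne–CO2 combination itself has not been shown. No ring is closed and no stereocentre is formed. Regioselectivity across the aryne is required and is secured by the C2' alkoxy group, which distorts the triple bond so that the distal carbon is the electrophilic one and the negative charge develops next to the oxygen. Chemoselectivity for phenoxide over carboxylate oxygen is required and rests on the far greater basicity and nucleophilicity of the phenoxide within the dianion. Carrying the ring A carboxyl as its potassium carboxylate denies the aryl anion the intramolecular acyl acceptor that an ester would offer (xanthone formation). Pre-forming the salt with KH in an aprotic solvent removes every O–H proton that would otherwise give the ether lacking the C1' carboxyl.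

Step 12
Reactants: 20 2-[2-carboxy-3-(methoxymethoxy)-5-methylphenoxy]-4-chloro-5-methoxy-3-(methoxymethoxy)benzoic acid
Product: 21 2-(2-carboxy-3-hydroxy-5-methylphenoxy)-4-chloro-3-hydroxy-5-methoxybenzoic acid
Conditions: 3 M aq HCl, THF, rt
Reagents that add atoms: none
Why: Acid-catalysed hydrolysis of both aryl MOM acetals; the aryl methyl ether, the aryl chloride and the diaryl ether are inert to dilute acid, and room temperature is kept to avoid decarboxylation of the ring B salicylic acid.

## Compound list

1 | 3-methoxyphenol | COc1cccc(O)c1 | starting material
2 | 1-methoxy-3-(methoxymethoxy)benzene | COCOc1cccc(OC)c1 | intermediate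
3 | [2-methoxy-6-(methoxymethoxy)phenyl]lithium | [Li]c1c(OC)cccc1OCOC | intermediate (not isolated)
4 | 2-chloro-1-methoxy-3-(methoxymethoxy)benzene | COCOc1cccc(OC)c1Cl | intermediate
5 | [3-chloro-4-methoxy-2-(methoxymethoxy)phenyl]lithium | [Li]c1ccc(OC)c(Cl)c1OCOC | intermediate (not isolated)
6 | dimethyl [3-chloro-4-methoxy-2-(methoxymethoxy)phenyl]boronate | COCOc1c(B(OC)OC)ccc(OC)c1Cl | intermediate (not isolated)
7 | 3-chloro-4-methoxy-2-(methoxymethoxy)phenol | COCOc1c(O)ccc(OC)c1Cl | intermediate
8 | 4-chloro-2-hydroxy-5-methoxy-3-(methoxymethoxy)benzaldehyde | COCOc1c(O)c(C=O)cc(OC)c1Cl | intermediate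
9 | 4-chloro-2-hydroxy-5-methoxy-3-(methoxymethoxy)benzoic acid | COCOc1c(O)c(C(=O)O)cc(OC)c1Cl | intermediate
10 | orcinol (5-methylbenzene-1,3-diol) | Cc1cc(O)cc(O)c1 | starting material
11 | 3-(methoxymethoxy)-5-methylphenol | COCOc1cc(C)cc(O)c1 | intermediate
12 | 3-(methoxymethoxy)-5-methylphenyl N,N-diethylcarbamate | CCN(CC)C(=O)Oc1cc(C)cc(OCOC)c1 | intermediate
13 | [2-(diethylcarbamoyloxy)-6-(methoxymethoxy)-4-methylphenyl]lithium | [Li]c1c(OCOC)cc(C)cc1OC(=O)N(CC)CC | intermediate (not isolated)
14 | 3-(methoxymethoxy)-5-methyl-2-(trimethylsilyl)phenyl N,N-diethylcarbamate | CCN(CC)C(=O)Oc1cc(C)cc(OCOC)c1[Si](C)(C)C | intermediate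
15 | 3-(methoxymethoxy)-5-methyl-2-(trimethylsilyl)phenol | COCOc1cc(C)cc(O)c1[Si](C)(C)C | intermediate
16 | 3-(methoxymethoxy)-5-methyl-2-(trimethylsilyl)phenyl trifluoromethanesulfonate | Cc1cc(OCOC)c([Si](C)(C)C)c(OS(=O)(=O)C(F)(F)F)c1 | intermediate
17 | carbon dioxide | O=C=O | starting material
18 | dipotassium 4-chloro-5-methoxy-3-(methoxymethoxy)-2-oxidobenzoate | [K+].[K+].COCOc1c([O-])c(C(=O)[O-])cc(OC)c1Cl | intermediate (not isolated)
19 | 3-(methoxymethoxy)-5-methylbenzyne (1-(methoxymethoxy)-5-methylcyclohexa-1,5-dien-3-yne) | COCOC1=CC(C)=CC#C1 | intermediate (not isolated)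
20 | 2-[2-carboxy-3-(methoxymethoxy)-5-methylphenoxy]-4-chloro-5-methoxy-3-(methoxymethoxy)benzoic acid | COc1cc(C(=O)O)c(Oc2cc(C)cc(OCOC)c2C(=O)O)c(OCOC)c1Cl | intermediate
21 | 2-(2-carboxy-3-hydroxy-5-methylphenoxy)-4-chloro-3-hydroxy-5-methoxybenzoic acid | COc1cc(C(=O)O)c(Oc2cc(C)cc(O)c2C(=O)O)c(O)c1Cl | target

## Step count and least certain steps

Total: 12 steps. Longest linear sequence: 7 steps (steps 1–5, 11, 12; the ring B branch, steps 6–10, 11, 12, is equally long).

**Step 11 (key step, new method).**
- Most likely to go wrong: protonation of the C1' aryl anion before it meets CO2, which gives the ether without the ring B carboxyl. Other risks are O-arylation at a carboxylate oxygen, and slow addition of the doubly ortho-substituted phenoxide so that the aryne is consumed by fluoride or by the product carboxylates. Reversible carbonate formation between phenoxide and CO2 may also lower the concentration of free nucleophile.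
- Fallback (known chemistry, from 9, returning at 20):
  - Acid 9 would be esterified with MeI and KHCO3 in DMF to methyl 4-chloro-2-hydroxy-5-methoxy-3-(methoxymethoxy)benzoate F1.
  - Separately, 3-bromo-5-methylphenol would be protected with MOMCl to 1-bromo-3-(methoxymethoxy)-5-methylbenzene F2. Deprotonation with LiN(i-Pr)2 between bromine and OMOM at −78 °C and formylation with DMF would give 2-bromo-6-(methoxymethoxy)-4-methylbenzaldehyde F3.
  - Ullmann coupling of F1 with F3 (CuI, picolinic acid, K3PO4, DMSO, 90 °C) would give methyl 4-chloro-2-[2-formyl-3-(methoxymethoxy)-5-methylphenoxy]-5-methoxy-3-(methoxymethoxy)benzoate F4.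
  - Pinnick oxidation would give 2-[3-chloro-4-methoxy-6-(methoxycarbonyl)-2-(methoxymethoxy)phenoxy]-6-(methoxymethoxy)-4-methylbenzoic acid F5, and saponification of the unhindered ring A ester with aqueous LiOH would return 20.
  - The hindered phenol is a poor Ullmann partner, which is why this is the reserve and not the plan.

**Step 3 (second metalation).**
- Most likely to go wrong: partial lithiation next to OMe instead of OMOM, or chlorine–lithium exchange, either of which would erode regiochemical purity.
- Fallback (from 4, returning at 7):
  - The acetal of 4 would be removed with HCl in methanol to give 2-chloro-3-methoxyphenol F6.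
  - Magnesium-mediated ortho-formylation at its only free ortho carbon would give 3-chloro-2-hydroxy-4-methoxybenzaldehyde F7.
  - Re-protection with MOMCl would give 3-chloro-4-methoxy-2-(methoxymethoxy)benzaldehyde F8.
  - Baeyer–Villiger oxidation with mCPBA would give 3-chloro-4-methoxy-2-(methoxymethoxy)phenyl formate F9, and methanolysis with K2CO3 would give 7.

**Step 5 (oxidation of the free salicylaldehyde).**
- Most likely to go wrong: oxidation or ring chlorination of the para-methoxyphenol unit by chlorine oxides competing with aldehyde oxidation.
- Fallback (from 8, returning at 9): the phenol would be masked by acetylation (Ac2O, pyridine) to 3-chloro-6-formyl-4-methoxy-2-(methoxymethoxy)phenyl acetate F10. Pinnick oxidation would give 2-(acetyloxy)-4-chloro-5-methoxy-3-(methoxymethoxy)benzoic acid F11, and aqueous LiOH would hydrolyse the acetate to 9.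

**Step 9 (carbamate cleavage).**
- Most likely to go wrong: incomplete reduction of the carbamate shielded by the ortho silyl group, or loss of the silyl group during work-up.
- Fallback (from 11, returning at 15), using a carbamate that leaves by elimination instead of reduction:
  - Phenol 11 and isopropyl isocyanate (Et3N) would give 3-(methoxymethoxy)-5-methylphenyl N-(propan-2-yl)carbamate F12.
  - N-silylation in the flask with TBSOTf and TMEDA would give 3-(methoxymethoxy)-5-methylphenyl N-[tert-butyl(dimethyl)silyl]-N-(propan-2-yl)carbamate F13.
  - Lithiation with n-BuLi/TMEDA at −78 °C, quench with TMSCl and aqueous work-up would give 3-(methoxymethoxy)-5-methyl-2-(trimethylsilyl)phenyl N-(propan-2-yl)carbamate F14.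
  - Et2NH and DBU in MeCN at 40 °C would release 15 by loss of the isocyanate.
  - The silyl triflate must be kept close to one equivalent so that it does not attack the acetal.

**Step 12 (final deprotection).**
- Most likely to go wrong: acid-promoted decarboxylation of the 2,6-dioxygenated ring B acid, or lactonisation between the C1' carboxyl and the freed C5 hydroxyl, if the acetals are slow to cleave and the conditions have to be forced.
- Fallback (from 20, returning at 21):
  - Both acids would be masked with allyl bromide and K2CO3 in DMF to give prop-2-en-1-yl 4-chloro-5-methoxy-3-(methoxymethoxy)-2-{3-(methoxymethoxy)-5-methyl-2-[(prop-2-en-1-yloxy)carbonyl]phenoxy}benzoate F15.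
  - The acetals would then be removed with aqueous HCl in THF, where no free acid can decarboxylate or lactonise, to give prop-2-en-1-yl 4-chloro-3-hydroxy-2-{3-hydroxy-5-methyl-2-[(prop-2-en-1-yloxy)carbonyl]phenoxy}-5-methoxybenzoate F16.
  - The allyl esters would be removed under neutral conditions with Pd(PPh3)4 (zerovalent palladium) and morpholine to give 21; the aryl chloride does not react with this catalyst at room temperature.

## Further compounds

F1 | step 11 | methyl 4-chloro-2-hydroxy-5-methoxy-3-(methoxymethoxy)benzoate | COCOc1c(O)c(C(=O)OC)cc(OC)c1Cl
F2 | step 11 | 1-bromo-3-(methoxymethoxy)-5-methylbenzene | COCOc1cc(C)cc(Br)c1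
F3 | step 11 | 2-bromo-6-(methoxymethoxy)-4-methylbenzaldehyde | COCOc1cc(C)cc(Br)c1C=O
F4 | step 11 | methyl 4-chloro-2-[2-formyl-3-(methoxymethoxy)-5-methylphenoxy]-5-methoxy-3-(methoxymethoxy)benzoate | COc1cc(C(=O)OC)c(Oc2cc(C)cc(OCOC)c2C=O)c(OCOC)c1Cl
F5 | step 11 | 2-[3-chloro-4-methoxy-6-(methoxycarbonyl)-2-(methoxymethoxy)phenoxy]-6-(methoxymethoxy)-4-methylbenzoic acid | COc1cc(C(=O)OC)c(Oc2cc(C)cc(OCOC)c2C(=O)O)c(OCOC)c1Cl
F6 | step 3 | 2-chloro-3-methoxyphenol | COc1cccc(O)c1Cl
F7 | step 3 | 3-chloro-2-hydroxy-4-methoxybenzaldehyde | COc1ccc(C=O)c(O)c1Cl
F8 | step 3 | 3-chloro-4-methoxy-2-(methoxymethoxy)benzaldehyde | COCOc1c(C=O)ccc(OC)c1Cl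
F9 | step 3 | 3-chloro-4-methoxy-2-(methoxymethoxy)phenyl formate | COCOc1c(OC=O)ccc(OC)c1Cl
F10 | step 5 | 3-chloro-6-formyl-4-methoxy-2-(methoxymethoxy)phenyl acetate | COCOc1c(OC(C)=O)c(C=O)cc(OC)c1Cl
F11 | step 5 | 2-(acetyloxy)-4-chloro-5-methoxy-3-(methoxymethoxy)benzoic acid | COCOc1c(OC(C)=O)c(C(=O)O)cc(OC)c1Cl
F12 | step 9 | 3-(methoxymethoxy)-5-methylphenyl N-(propan-2-yl)carbamate | CC(C)NC(=O)Oc1cc(C)cc(OCOC)c1
F13 | step 9 | 3-(methoxymethoxy)-5-methylphenyl N-[tert-butyl(dimethyl)silyl]-N-(propan-2-yl)carbamate | CC(C)N(C(=O)Oc1cc(C)cc(OCOC)c1)[Si](C)(C)C(C)(C)C
F14 | step 9 | 3-(methoxymethoxy)-5-methyl-2-(trimethylsilyl)phenyl N-(propan-2-yl)carbamate | CC(C)NC(=O)Oc1cc(C)cc(OCOC)c1[Si](C)(C)C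
F15 | step 12 | prop-2-en-1-yl 4-chloro-5-methoxy-3-(methoxymethoxy)-2-{3-(methoxymethoxy)-5-methyl-2-[(prop-2-en-1-yloxy)carbonyl]phenoxy}benzoate | COc1cc(C(=O)OCC=C)c(Oc2cc(C)cc(OCOC)c2C(=O)OCC=C)c(OCOC)c1Cl
F16 | step 12 | prop-2-en-1-yl 4-chloro-3-hydroxy-2-{3-hydroxy-5-methyl-2-[(prop-2-en-1-yloxy)carbonyl]phenoxy}-5-methoxybenzoate | COc1cc(C(=O)OCC=C)c(Oc2cc(C)cc(O)c2C(=O)OCC=C)c(O)c1Cl
A1 | alternative 1 | methyl 3-hydroxy-5-methoxy-2-[2-(methoxycarbonyl)-3-(methoxymethoxy)-5-methylphenoxy]-4-(trimethylsilyl)benzoate | COC(=O)c1cc(OC)c([Si](C)(C)C)c(O)c1Oc1cc(C)cc(OCOC)c1C(=O)OC
A2 | alternative 1 | methyl 2-{[2-(diazoacetyl)-3-methoxy-3-oxoprop-1-en-1-yl]oxy}-6-(methoxymethoxy)-4-methylbenzoate | COC(=O)C(=COc1cc(C)cc(OCOC)c1C(=O)OC)C(=O)C=[N+]=[N-]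
A3 | alternative 1 | (methoxyethynyl)trimethylsilane | COC#C[Si](C)(C)C
A4 | alternative 2 | 2-[2-(tert-butoxycarbonyl)-3-hydroxy-5-methylphenoxy]-4-chloro-5-methoxy-3-(methoxymethoxy)benzoic acid | COc1cc(C(=O)O)c(Oc2cc(C)cc(O)c2C(=O)OC(C)(C)C)c(OCOC)c1Cl
A5 | alternative 2 | 1-tert-butyl 7-methyl (4Z)-5-methylhept-4-en-2-ynedioate | CC(C)(C)OC(=O)C#C/C=C(/C)CC(=O)OC
A6 | alternative 3 | tert-butyl 4-chloro-2-[3-hydroxy-2-(methoxycarbonyl)-5-methylphenoxy]-5-methoxy-3-(methoxymethoxy)benzoate | COC(=O)c1c(O)cc(C)cc1Oc1c(OCOC)c(Cl)c(OC)cc1C(=O)OC(C)(C)C
A7 | alternative 3 | methyl 3-[2-(tert-butoxycarbonyl)-5-chloro-4-methoxy-6-(methoxymethoxy)phenoxy]-5-methyl-2-(prop-2-enoyl)hexa-2,5-dienoate | COC(=O)C(C(=O)C=C)=C(CC(C)=C)Oc1c(OCOC)c(Cl)c(OC)cc1C(=O)OC(C)(C)C
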